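Compound numbers refer to the list after the steps.

## The problem

Compound 20 is a 5-deoxyflavanone. Its benzene ring A (C4a, C5, C6, C7, C8, C8a) is fused to the dihydropyranone ring C (O1, C2, C3, C4); the catechol ring B sits on C2, a methoxy group on C7 and an (E)-4-hydroxy-3-methylbut-2-enyl chain on C8. C2 is the only stereocenter, so nothing in the molecule can relay its configuration and a catalyst has to set it. Being benzylic, bonded to O1 and β to the C4 carbonyl, C2 is lost by retro-oxa-Michael opening of ring C whenever base is present, most easily once the 4'-hydroxyl is free. The C8 chain lies between the C7 oxygen and O1, the most hindered position of ring A, and a finished 7-oxygenated flavanone would offer an electrophile C6 as well as C8; the trisubstituted alkene must stay E and the catechol must travel masked by groups that come off without base. The feature that opens a shortcut is the pattern of ring A: oxygen on C7 and C8a in a 1,3 relation, carbon on C8 and C4a, hydrogen on C5 and C6. This is the pattern of a chain C4–C4a–C8a–C8–C7–C6–C5 with carbonyl carbons at C4, C8a and C7 and an aldehyde-level carbon at C5. If O1, C8a, C4a and C4 are already held as the enol ether and ketone of a 2,3-dihydro-4H-pyran-4-one, C4a is the nucleophilic α-carbon of a vinylogous ester that the C5 aldehyde reaches through a six-membered transition state. C8 is then still an sp3 carbon between two acyl groups and takes the side chain by simple enolate alkylation.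

## Retrosynthesis

**20 to 19 to 18.** No skeletal bond is cut first. The three silyl ethers of 19 are removed last, and the C7 methyl ether of 19 is traced to the phenol 18. The order follows from the key step, which delivers the C7 oxygen as a phenol formed from a ketone. Both forward reactions must avoid base: a silver-assisted methylation and an acidic fluoride source.

**18 to 15 (key disconnection).** The C4a–C5 bond of ring A is cut, together with the C5=C6 unsaturation that arises by loss of water. This leads to dihydropyranone 15, whose C6 substituent is a 4,4-dimethoxy-2-oxobutyl chain bearing the side chain on its first carbon. Cuts at C4–C4a or O1–C2 would keep ring A and leave the C6/C8 regiochemistry and the hindered C8 position to be solved on an arene. This cut removes the arene altogether, so 15 has no aromatic substitution problem and its C8 configuration is irrelevant. The forward reaction must free the C5 aldehyde under weak acid, let C4a add to it, and aromatise without opening ring C at C2.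

**15 to 11 and 14.** The C8–CH2 bond to the side chain is cut. In 11, C8 is a methylene between the C7 ketone and the vinylogous ester, acidic enough for one equivalent of a hydride base that never reaches C3. An allylic chloride with fixed E geometry is preferred to a palladium-allyl route from the vinyl epoxide, which would leave the alkene geometry open. A tert-butyldiphenylsilyl ether is chosen for the chain because it has to survive the aqueous acid of the key step. The forward reaction must alkylate at carbon, and only once.

**14 to 13 to 12.** The silyl ether is removed and the chloro alcohol 13 is traced to 2-methyl-2-vinyloxirane 12 by an SN2' opening with chloride. This supplies all five side-chain carbons with the correct oxygen and the E alkene in one step.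

**11 to 7 and 9 (through 10).** Two bonds are cut: O1–C8a of ring C and C8–C7 of the chain. This gives the open δ-hydroxy-β-diketone 7 and the acyl donor 9. The other order, closing ring C first and acylating afterwards, would need γ-deprotonation of a cyclic β-alkoxy enone that still has α' protons at C3; kinetic deprotonation goes to C3, and a C3 enolate can expel O1 and destroy C2. In the open compound the polyanion forms at the terminal methyl with normal β-diketone regiochemistry. Afterwards the C2 hydroxyl can reach only the C8a carbonyl in a six-membered ring, so the triketone 10 folds one way. The forward reaction must stop at the ketone, hence a Weinreb amide, and must close ring C with an acid too weak to touch the acetal.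

**9 to 8.** The amide is made from methyl 3,3-dimethoxypropanoate 8, which carries C7, C6 and C5 at the right oxidation levels.

**7 to 2 and 5 (through 6).** The C2–C3 bond is cut in the aldol sense. A catalytic enantioselective vinylogous Mukaiyama aldol addition of a symmetric bis(silyloxy)diene to an aromatic aldehyde is of a well-known type and sets C2 at the very start. The forward reaction must give the S carbinol and release it without dehydration.

**2 to 1 and 5 to 3 (through 4).** Silylation of 3,4-dihydroxybenzaldehyde 1 and exhaustive silyl enol ether formation from acetylacetone 3 complete the analysis.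

## Roads not taken

**Alternative 1: Friedel–Crafts closure of a β-aryloxy acid.**
- Cut: C4–C4a.
- Forward key step: acid A2, made by Mitsunobu etherification of a phenol with an (R)-configured benzylic β-hydroxy ester (inversion) and ester cleavage, is activated as its chloride with (COCl)2 and closed with SnCl4, or as a mixed anhydride with trifluoroacetic anhydride, to bromoflavanone A1. The chain is then attached by palladium-catalysed allylation at the C8–Br bond.
- Merits: every reaction is of a known type, ring A is bought complete, and the acylation can only go para to the methoxy group and ortho to the ether oxygen.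
- Weak points: the Mitsunobu reaction at a benzylic carbinol next to an oxygenated aryl ring can leak through an ion pair or eliminate to a cinnamate. The activated β-aryloxy acid can fragment by β-elimination under the Lewis acid. The chain must be coupled at a carbon flanked by two oxygen substituents, with risk of allyl transposition and E/Z loss, on a molecule that already holds the base-sensitive C2. The aryl acetates must then come off without base.
- Comparison: in reliability of the single steps this road is ahead, because the chosen plan rests on a ring closure without direct precedent. The chosen plan sets against it that the chain enters at an sp3 carbon with secured geometry, that C2 comes from a catalytic aldol and is never the site of a substitution, that no late metal-catalysed coupling is needed, and that the longest linear sequence is seven steps.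

**Alternative 2: ring A by Diels–Alder reaction of a Brassard-type diene.**
- Cut: C4a–C8a and C5–C6.
- Forward key step: diene A4 and but-3-yn-2-one A5 undergo a Diels–Alder reaction, and loss of methanol aromatises the adduct to acetophenone A3.
- Merits: the polarisation of both partners dictates the regiochemistry, and hydroxyl, chain and methoxy group are placed in one step. Cycloaddition and aromatisation of such dienes with alkynones is known chemistry, which the chosen key step is not.
- Weak points: A3 contains neither ring C nor C2. It still has to be condensed with 2 to chalcone A6, and A6 has to be closed enantioselectively. A 2'-hydroxychalcone without an extra activating group has no dependable catalytic oxa-Michael closure, and the closure is reversible under base. A4 is a 2-substituted, hydrolytically labile diene that takes several steps from a β-keto ester.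
- Comparison: ring A is made on firmer ground here, but the route is longer and leaves the only stereocenter to its weakest step. The chosen plan reverses the order of risk: the stereocenter first by a known reaction, ring A last.

**Alternative 3: asymmetric ortho-quinone methide cycloaddition.**
- Cut: C3–C4 and O1–C2.
- Forward key step: under a chiral BINOL-derived phosphoric acid, acetal A8 loses methanol to a 4-methoxy ortho-quinone methide, which adds styrene A9 in an oxa-[4+2] reaction to give the cis-4-methoxyflavan A7.
- Merits: this is the most convergent road. It forms ring C, two bonds and C2 in one catalytic step, which no step of the chosen plan matches, and both halves are simple arenes.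
- Weak points: A9 has no hydrogen-bonding handle for the catalyst and its acetates lower its nucleophilicity, so rate and facial control are uncertain. C4 arrives as a methyl ether at the alcohol oxidation level and needs ether cleavage and oxidation next to electron-rich rings and an allylic silyl ether. A8 itself needs regioselective C-allylation and formylation of a resorcinol derivative, which is the C6/C8 problem the chosen plan avoids.
- Comparison: if the enantioselectivity were secured, this road would be shorter in concept. The chosen plan sets against it an aldol of established type for C2 and a ring A whose substitution pattern is built in.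

Key step: step 9

Assumption: with diene 5 the Ti(OiPr)4/BINOL catalyst is taken to show the facial preference usual for the related acetoacetate-derived diene, (S)-BINOL leading to the S carbinol of an aromatic aldehyde; if the sense proves opposite, (R)-BINOL is used and nothing else changes.

Assumption: 2-methyl-2-vinyloxirane 12, the monoepoxide of isoprene, is bought as such.

## Route

Step 1
Reactants: 1 3,4-dihydroxybenzaldehyde
Product: 2 3,4-bis(tert-butyldimethylsilyloxy)benzaldehyde
Conditions: TBSCl (2.4 equiv), imidazole (5 equiv), DMF, rt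
Reagents that add atoms: tert-butyldimethylsilyl chloride (TBSCl), CC(C)(C)[Si](C)(C)Cl
Why: Standard silylation of both phenols; aryl silyl ethers tolerate the titanium catalyst, the amide base and the weak acids that follow and are removed at the end by fluoride without base.

Step 2
Reactants: 3 acetylacetone
Product: 5 (3Z)-2,4-bis(trimethylsilyloxy)penta-1,3-diene, via mono-silyl enol ether 4 (not isolated)
Conditions: TMSOTf (2.1 equiv), Et3N (2.3 equiv), Et2O, 0 °C to rt
Reagents that add atoms: trimethylsilyl trifluoromethanesulfonate (TMSOTf), C[Si](C)(C)OS(=O)(=O)C(F)(F)F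
Why: Exhaustive soft enolisation of a β-diketone with a silyl triflate and an amine; the enol ether 4 forms first and is silylated a second time at its methyl ketone to give the 1,3-bis(silyloxy)diene.

Step 3
Reactants: 2 3,4-bis(tert-butyldimethylsilyloxy)benzaldehyde; 5 (3Z)-2,4-bis(trimethylsilyloxy)penta-1,3-diene
Product: 7 (6S)-6-[3,4-bis(tert-butyldimethylsilyloxy)phenyl]-6-hydroxyhexane-2,4-dione, via bis-trimethylsilyl aldol adduct 6 (not isolated)
Conditions: Ti(OiPr)4 (10 mol %), (S)-BINOL (10 mol %), 4 Å MS, THF, −78 to −20 °C; then 1 M HCl, THF, 0 °C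
Reagents that add atoms: none
Why: Catalytic enantioselective vinylogous Mukaiyama aldol addition; the terminal carbon of 5 attacks the aldehyde held in the BINOL–titanium complex, whose chiral environment exposes one carbonyl face, so that the stereocenter (later C2) is set here as S. Cold dilute acid then removes both trimethylsilyl groups of 6 without dehydrating or cyclising the product.

Step 4
Reactants: 8 methyl 3,3-dimethoxypropanoate
Product: 9 N,3,3-trimethoxy-N-methylpropanamide
Conditions: MeNHOMe·HCl (1.5 equiv), iPrMgCl (3.0 equiv), THF, −20 °C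
Reagents that add atoms: N,O-dimethylhydroxylamine hydrochloride, CNOC.Cl
Why: Weinreb amide formation from an ester with the magnesium amide of N,O-dimethylhydroxylamine; the amide lets the next acylation stop at the ketone through its chelated tetrahedral adduct.

Step 5
Reactants: 7 (6S)-6-[3,4-bis(tert-butyldimethylsilyloxy)phenyl]-6-hydroxyhexane-2,4-dione; 9 N,3,3-trimethoxy-N-methylpropanamide
Product: 11 (2S)-2-[3,4-bis(tert-butyldimethylsilyloxy)phenyl]-6-(4,4-dimethoxy-2-oxobutyl)-2,3-dihydro-4H-pyran-4-one, via hydroxy triketone 10 (not isolated)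
Conditions: LiN(iPr)2 (3.2 equiv), THF, −78 to −20 °C; 9, −78 to −20 °C; AcOH, −78 °C; then PPTS (10 mol %), MgSO4, CH2Cl2, rt
Reagents that add atoms: none
Why: γ-Acylation of a β-diketone polyanion: after the hydroxyl and the central methylene, the third deprotonation goes to the terminal methyl and not to the methylene next to the alkoxide-bearing carbon, and this carbanion adds to the Weinreb amide to give 10 on acidification. The hydroxyl of 10 can reach only the C8a carbonyl in a six-membered hemiketal, which PPTS dehydrates to the vinylogous ester 11 without ionising the dimethyl acetal; the C2–O bond is never broken, so the configuration is kept.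

Step 6
Reactants: 12 2-methyl-2-vinyloxirane
Product: 13 (2E)-4-chloro-2-methylbut-2-en-1-ol
Conditions: TiCl4 (1.0 equiv), CH2Cl2, −85 °C; aqueous work-up
Reagents that add atoms: titanium tetrachloride, Cl[Ti](Cl)(Cl)Cl
Why: Lewis-acid-promoted SN2' opening of a vinyl epoxide by chloride, an established route to this chloro alcohol; the E alkene is expected because the titanium-bound oxymethylene group, the bulkier substituent on the epoxide carbon, lies anti to the vinyl terminus in the reacting conformer.

Step 7
Reactants: 13 (2E)-4-chloro-2-methylbut-2-en-1-ol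
Product: 14 tert-butyl{[(2E)-4-chloro-2-methylbut-2-en-1-yl]oxy}diphenylsilane
Conditions: TBDPSCl (1.1 equiv), imidazole (2 equiv), CH2Cl2, 0 °C
Reagents that add atoms: tert-butyldiphenylsilyl chloride (TBDPSCl), CC(C)(C)[Si](Cl)(c1ccccc1)c1ccccc1
Why: Silylation of a primary alcohol, fast enough at 0 °C to leave the allylic chloride untouched; the tert-butyldiphenylsilyl ether is chosen because it withstands the aqueous acid of step 9.

Step 8
Reactants: 11 (2S)-2-[3,4-bis(tert-butyldimethylsilyloxy)phenyl]-6-(4,4-dimethoxy-2-oxobutyl)-2,3-dihydro-4H-pyran-4-one; 14 tert-butyl{[(2E)-4-chloro-2-methylbut-2-en-1-yl]oxy}diphenylsilane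
Product: 15 (2S)-2-[3,4-bis(tert-butyldimethylsilyloxy)phenyl]-6-{1-[(2E)-4-(tert-butyldiphenylsilyloxy)-3-methylbut-2-en-1-yl]-4,4-dimethoxy-2-oxobutyl}-2,3-dihydro-4H-pyran-4-one (both C8 epimers)
Conditions: NaH (1.0 equiv), THF/DMF (4:1), 0 °C; then 14 (1.05 equiv), 0 °C to rt
Reagents that add atoms: none
Why: C-alkylation of a stabilised enolate: C8 lies between the C7 ketone and the vinylogous ester, so one equivalent of NaH deprotonates there alone and the C3 protons stay untouched. SN2 displacement at the primary allylic chloride keeps the E alkene; the new C8 stereocenter forms without control and disappears in step 9.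

Step 9
Reactants: 15 (2S)-2-[3,4-bis(tert-butyldimethylsilyloxy)phenyl]-6-{1-[(2E)-4-(tert-butyldiphenylsilyloxy)-3-methylbut-2-en-1-yl]-4,4-dimethoxy-2-oxobutyl}-2,3-dihydro-4H-pyran-4-one
Product: 18 (2S)-2-[3,4-bis(tert-butyldimethylsilyloxy)phenyl]-8-[(2E)-4-(tert-butyldiphenylsilyloxy)-3-methylbut-2-en-1-yl]-7-hydroxy-2,3-dihydro-4H-chromen-4-one, via keto aldehyde 16 (not isolated), via cyclic aldol 17 (not isolated)
Conditions: AcOH/THF/H2O (3:1:1), 45 °C
Reagents that add atoms: none
Why: Proposed new method: aqueous acetic acid hydrolyses the dimethyl acetal of 15 to the largely enolised β-keto aldehyde 16; C4a, the α-carbon of the vinylogous ester and, after enolisation at the doubly activated C8, the end of an extended dienol, adds to the protonated C5 carbonyl to give aldol 17, which loses water across C5–C6 and enolises at C8 to the phenol 18. The closest known reaction type is the biomimetic aldol condensation and aromatisation of masked β-polycarbonyl chains to resorcinol rings, in which a free active methylene and not a dihydropyranone carbon is the nucleophile. Ring A closes in a 6-(enolendo)-exo-trig mode, with the enol ether double bond C4a=C8a inside the new ring and the aldehyde C=O outside it. No new stereocenter is formed: the C8 epimers of 15 converge because C8 becomes sp2, and C2 is not involved. The step needs one mode of folding and an intact C2: the pyranone holds C4, C4a and C8a so that the C5 aldehyde reaches only C4a through a six-membered transition state (C3 would need an eight-membered and C8 a four-membered one), and the medium is kept weakly acidic so that neither opening of ring C at C2 nor loss of the silyl ethers sets in. Aromatisation makes the sequence irreversible.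

Step 10
Reactants: 18 (2S)-2-[3,4-bis(tert-butyldimethylsilyloxy)phenyl]-8-[(2E)-4-(tert-butyldiphenylsilyloxy)-3-methylbut-2-en-1-yl]-7-hydroxy-2,3-dihydro-4H-chromen-4-one
Product: 19 (2S)-2-[3,4-bis(tert-butyldimethylsilyloxy)phenyl]-8-[(2E)-4-(tert-butyldiphenylsilyloxy)-3-methylbut-2-en-1-yl]-7-methoxy-2,3-dihydro-4H-chromen-4-one
Conditions: MeI (3 equiv), Ag2O (1.5 equiv), MeCN, rt, dark
Reagents that add atoms: iodomethane (MeI), CI
Why: Silver-assisted O-methylation of the acidic para-acyl phenol; no free phenoxide or carbonate is present, so ring C is not opened at C2 and the aryl silyl ethers are not attacked.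

Step 11
Reactants: 19 (2S)-2-[3,4-bis(tert-butyldimethylsilyloxy)phenyl]-8-[(2E)-4-(tert-butyldiphenylsilyloxy)-3-methylbut-2-en-1-yl]-7-methoxy-2,3-dihydro-4H-chromen-4-one
Product: 20 (2S)-2-(3,4-dihydroxyphenyl)-8-[(2E)-4-hydroxy-3-methylbut-2-en-1-yl]-7-methoxy-2,3-dihydro-4H-chromen-4-one
Conditions: HF·pyridine (excess), pyridine, THF, 0 °C to rt, under argon
Reagents that add atoms: none
Why: Fluoride-mediated desilylation in an acidic, buffered medium removes the two aryl silyl ethers and the primary tert-butyldiphenylsilyl ether in one operation; without base the free 4'-hydroxyflavanone keeps its C2 configuration.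

## Compound list

1 | 3,4-dihydroxybenzaldehyde | O=Cc1ccc(O)c(O)c1 | starting material
2 | 3,4-bis(tert-butyldimethylsilyloxy)benzaldehyde | O=Cc1ccc(O[Si](C)(C)C(C)(C)C)c(O[Si](C)(C)C(C)(C)C)c1 | intermediate
3 | acetylacetone (pentane-2,4-dione) | CC(=O)CC(C)=O | starting material
4 | (3Z)-4-(trimethylsilyloxy)pent-3-en-2-one | CC(=O)/C=C(\O[Si](C)(C)C)C | intermediate (not isolated)
5 | (3Z)-2,4-bis(trimethylsilyloxy)penta-1,3-diene | C=C(O[Si](C)(C)C)/C=C(\O[Si](C)(C)C)C | intermediate
6 | (2Z,6S)-6-[3,4-bis(tert-butyldimethylsilyloxy)phenyl]-2,6-bis(trimethylsilyloxy)hex-2-en-4-one | C/C(O[Si](C)(C)C)=C/C(=O)C[C@H](O[Si](C)(C)C)c1ccc(O[Si](C)(C)C(C)(C)C)c(O[Si](C)(C)C(C)(C)C)c1 | intermediate (not isolated)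
7 | (6S)-6-[3,4-bis(tert-butyldimethylsilyloxy)phenyl]-6-hydroxyhexane-2,4-dione | CC(=O)CC(=O)C[C@H](O)c1ccc(O[Si](C)(C)C(C)(C)C)c(O[Si](C)(C)C(C)(C)C)c1 | intermediate
8 | methyl 3,3-dimethoxypropanoate | COC(=O)CC(OC)OC | starting material
9 | N,3,3-trimethoxy-N-methylpropanamide | CON(C)C(=O)CC(OC)OC | intermediate
10 | (9S)-9-[3,4-bis(tert-butyldimethylsilyloxy)phenyl]-9-hydroxy-1,1-dimethoxynonane-3,5,7-trione | COC(OC)CC(=O)CC(=O)CC(=O)C[C@H](O)c1ccc(O[Si](C)(C)C(C)(C)C)c(O[Si](C)(C)C(C)(C)C)c1 | intermediate (not isolated)
11 | (2S)-2-[3,4-bis(tert-butyldimethylsilyloxy)phenyl]-6-(4,4-dimethoxy-2-oxobutyl)-2,3-dihydro-4H-pyran-4-one | O=C1C[C@@H](c2ccc(O[Si](C)(C)C(C)(C)C)c(O[Si](C)(C)C(C)(C)C)c2)OC(CC(=O)CC(OC)OC)=C1 | intermediate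
12 | 2-methyl-2-vinyloxirane (racemic) | CC1(C=C)CO1 | starting material
13 | (2E)-4-chloro-2-methylbut-2-en-1-ol | ClC/C=C(\C)CO | intermediate
14 | tert-butyl{[(2E)-4-chloro-2-methylbut-2-en-1-yl]oxy}diphenylsilane | ClC/C=C(\C)CO[Si](c1ccccc1)(c1ccccc1)C(C)(C)C | intermediate
15 | (2S)-2-[3,4-bis(tert-butyldimethylsilyloxy)phenyl]-6-{1-[(2E)-4-(tert-butyldiphenylsilyloxy)-3-methylbut-2-en-1-yl]-4,4-dimethoxy-2-oxobutyl}-2,3-dihydro-4H-pyran-4-one, both C8 epimers | O=C1C[C@@H](c2ccc(O[Si](C)(C)C(C)(C)C)c(O[Si](C)(C)C(C)(C)C)c2)OC(C(C/C=C(\C)CO[Si](c2ccccc2)(c2ccccc2)C(C)(C)C)C(=O)CC(OC)OC)=C1 | intermediate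
16 | (2S)-2-[3,4-bis(tert-butyldimethylsilyloxy)phenyl]-6-{1-[(2E)-4-(tert-butyldiphenylsilyloxy)-3-methylbut-2-en-1-yl]-2,4-dioxobutyl}-2,3-dihydro-4H-pyran-4-one | O=C1C[C@@H](c2ccc(O[Si](C)(C)C(C)(C)C)c(O[Si](C)(C)C(C)(C)C)c2)OC(C(C/C=C(\C)CO[Si](c2ccccc2)(c2ccccc2)C(C)(C)C)C(=O)CC=O)=C1 | intermediate (not isolated)
17 | (2S)-2-[3,4-bis(tert-butyldimethylsilyloxy)phenyl]-8-[(2E)-4-(tert-butyldiphenylsilyloxy)-3-methylbut-2-en-1-yl]-5-hydroxy-2,3,5,6-tetrahydro-4H-chromene-4,7(8H)-dione, mixture at C5 and C8 | O=C1C[C@@H](c2ccc(O[Si](C)(C)C(C)(C)C)c(O[Si](C)(C)C(C)(C)C)c2)OC2=C1C(O)CC(=O)C2C/C=C(\C)CO[Si](c1ccccc1)(c1ccccc1)C(C)(C)C | intermediate (not isolated)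
18 | (2S)-2-[3,4-bis(tert-butyldimethylsilyloxy)phenyl]-8-[(2E)-4-(tert-butyldiphenylsilyloxy)-3-methylbut-2-en-1-yl]-7-hydroxy-2,3-dihydro-4H-chromen-4-one | Oc1ccc2c(c1C/C=C(\C)CO[Si](c3ccccc3)(c3ccccc3)C(C)(C)C)O[C@H](c1ccc(O[Si](C)(C)C(C)(C)C)c(O[Si](C)(C)C(C)(C)C)c1)CC2=O | intermediate
19 | (2S)-2-[3,4-bis(tert-butyldimethylsilyloxy)phenyl]-8-[(2E)-4-(tert-butyldiphenylsilyloxy)-3-methylbut-2-en-1-yl]-7-methoxy-2,3-dihydro-4H-chromen-4-one | COc1ccc2c(c1C/C=C(\C)CO[Si](c3ccccc3)(c3ccccc3)C(C)(C)C)O[C@H](c1ccc(O[Si](C)(C)C(C)(C)C)c(O[Si](C)(C)C(C)(C)C)c1)CC2=O | intermediate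
20 | (2S)-2-(3,4-dihydroxyphenyl)-8-[(2E)-4-hydroxy-3-methylbut-2-en-1-yl]-7-methoxy-2,3-dihydro-4H-chromen-4-one | COc1ccc2c(c1C/C=C(\C)CO)O[C@H](c1ccc(O)c(O)c1)CC2=O | target

## Step count and least certain steps

Total step count: 11. Longest linear sequence: 7 steps (steps 1, 3, 5, 8, 9, 10, 11 from 1; the sequence 2, 3, 5, 8, 9, 10, 11 from 3 is equally long).

**Step 9 (key step, proposed new method).**
- Most likely failure: the freed keto aldehyde rests as its stable enol and the enol ether carbon C4a fails to attack. Prolonged heating in aqueous acid then leads to hydration of the vinylogous ester, opening of ring C with erosion of C2, or loss of the aryl silyl ethers.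
- Fallback (from 15, back at 18): two known reaction types are used in sequence. 15 is converted with TMSOTf and Et3N into the trimethylsilyl enol ether of its C7 ketone F1. A catalytic amount of TMSOTf in CH2Cl2 at −78 °C then ionises the dimethyl acetal, and the silyl polyenol ether adds through C4a in an intramolecular Mukaiyama aldol addition to an acetal, giving the 5-methoxy diketone F2. On warming with PPTS, F2 loses methanol and enolises to 18.

**Step 5.**
- Most likely failure: incomplete formation of the trianion, or proton transfer from the α-methylene of 9 followed by β-elimination of methoxide, competes with acylation. On acidification, 10 may also fold to a 4-pyranone or a carbocycle before the hydroxyl closes ring C.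
- Fallback (from 7, back at 11): the hydroxyl is taken out of play. 7 is silylated with Et3SiCl and imidazole to the triethylsilyl ether F3, whose ordinary diketone dianion (2.2 equiv LiN(iPr)2) is acylated with 9 to the silylated triketone F4. PPTS in methanol, in which the dimethyl acetal is safe, then removes the triethylsilyl group and closes the dihydropyranone to 11.

**Step 3.**
- Most likely failure: poor facial selectivity or slow turnover with the electron-rich, bulky aldehyde 2, and dehydration or premature cyclisation of the aldol during desilylation.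
- Fallback (from 2 and 3, back at 7): the dianion of 3 (2 equiv LiN(iPr)2, THF) adds to 2 to give the racemic aldol F5. Candida antarctica lipase B with vinyl acetate, following the usual enantiopreference of lipases for secondary aryl carbinols, acetylates the R enantiomer to the acetate F6 and leaves 7, which is separated.

**Step 8.**
- Most likely failure: alkylation at oxygen or at C4a instead of C8, a second alkylation at C8, or silyl loss from the catechol under the basic conditions.
- Fallback (from 11 and 12, back at 15): a neutral Tsuji–Trost reaction replaces the base. Pd(PPh3)4 (5 mol %) in THF opens 12 to a π-allyl alkoxide that deprotonates 11 and is attacked by the C8 carbon at its unsubstituted end, giving the allylic alcohol F7. E/Z isomers are separated if needed, and TBDPSCl with imidazole converts F7 into 15.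

## Further compounds

F1 | step 9 | (2S)-2-[3,4-bis(tert-butyldimethylsilyloxy)phenyl]-6-{1-[(2E)-4-(tert-butyldiphenylsilyloxy)-3-methylbut-2-en-1-yl]-4,4-dimethoxy-2-(trimethylsilyloxy)but-1-en-1-yl}-2,3-dihydro-4H-pyran-4-one (enol ether geometry open) | O=C1C[C@@H](c2ccc(O[Si](C)(C)C(C)(C)C)c(O[Si](C)(C)C(C)(C)C)c2)OC(C(C/C=C(\C)CO[Si](c2ccccc2)(c2ccccc2)C(C)(C)C)=C(O[Si](C)(C)C)CC(OC)OC)=C1
F2 | step 9 | (2S)-2-[3,4-bis(tert-butyldimethylsilyloxy)phenyl]-8-[(2E)-4-(tert-butyldiphenylsilyloxy)-3-methylbut-2-en-1-yl]-5-methoxy-2,3,5,6-tetrahydro-4H-chromene-4,7(8H)-dione (mixture at C5 and C8) | O=C1C[C@@H](c2ccc(O[Si](C)(C)C(C)(C)C)c(O[Si](C)(C)C(C)(C)C)c2)OC2=C1C(OC)CC(=O)C2C/C=C(\C)CO[Si](c1ccccc1)(c1ccccc1)C(C)(C)C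
F3 | step 5 | (6S)-6-[3,4-bis(tert-butyldimethylsilyloxy)phenyl]-6-(triethylsilyloxy)hexane-2,4-dione | CC(=O)CC(=O)C[C@H](O[Si](CC)(CC)CC)c1ccc(O[Si](C)(C)C(C)(C)C)c(O[Si](C)(C)C(C)(C)C)c1
F4 | step 5 | (9S)-9-[3,4-bis(tert-butyldimethylsilyloxy)phenyl]-1,1-dimethoxy-9-(triethylsilyloxy)nonane-3,5,7-trione | COC(OC)CC(=O)CC(=O)CC(=O)C[C@H](O[Si](CC)(CC)CC)c1ccc(O[Si](C)(C)C(C)(C)C)c(O[Si](C)(C)C(C)(C)C)c1
F5 | step 3 | racemic 6-[3,4-bis(tert-butyldimethylsilyloxy)phenyl]-6-hydroxyhexane-2,4-dione | CC(=O)CC(=O)CC(O)c1ccc(O[Si](C)(C)C(C)(C)C)c(O[Si](C)(C)C(C)(C)C)c1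
F6 | step 3 | (1R)-1-[3,4-bis(tert-butyldimethylsilyloxy)phenyl]-3,5-dioxohexyl acetate | CC(=O)CC(=O)C[C@@H](OC(C)=O)c1ccc(O[Si](C)(C)C(C)(C)C)c(O[Si](C)(C)C(C)(C)C)c1
F7 | step 8 | (2S)-2-[3,4-bis(tert-butyldimethylsilyloxy)phenyl]-6-{1-[(2E)-4-hydroxy-3-methylbut-2-en-1-yl]-4,4-dimethoxy-2-oxobutyl}-2,3-dihydro-4H-pyran-4-one (both C8 epimers) | O=C1C[C@@H](c2ccc(O[Si](C)(C)C(C)(C)C)c(O[Si](C)(C)C(C)(C)C)c2)OC(C(C/C=C(\C)CO)C(=O)CC(OC)OC)=C1
A1 | alternative 1 | (2S)-8-bromo-7-methoxy-3',4'-diacetoxyflavanone | COc1ccc2c(c1Br)O[C@H](c1ccc(OC(C)=O)c(OC(C)=O)c1)CC2=O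
A2 | alternative 1 | (3S)-3-(2-bromo-3-methoxyphenoxy)-3-(3,4-diacetoxyphenyl)propanoic acid | O=C(O)C[C@H](Oc1cccc(OC)c1Br)c1ccc(OC(C)=O)c(OC(C)=O)c1
A3 | alternative 2 | 2'-hydroxy-4'-methoxy-3'-[(E)-4-(tert-butyldimethylsilyloxy)-3-methylbut-2-enyl]acetophenone | COc1ccc(C(C)=O)c(O)c1C/C=C(\C)CO[Si](C)(C)C(C)(C)C
A4 | alternative 2 | 1,3-dimethoxy-1-(trimethylsilyloxy)-2-[(2E)-4-(tert-butyldimethylsilyloxy)-3-methylbut-2-en-1-yl]buta-1,3-diene (ketene acetal geometry open) | C=C(OC)C(C/C=C(\C)CO[Si](C)(C)C(C)(C)C)=C(OC)O[Si](C)(C)C
A5 | alternative 2 | but-3-yn-2-one | C#CC(C)=O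
A6 | alternative 2 | (2E)-3-[3,4-bis(tert-butyldimethylsilyloxy)phenyl]-1-{2-hydroxy-4-methoxy-3-[(2E)-4-(tert-butyldimethylsilyloxy)-3-methylbut-2-en-1-yl]phenyl}prop-2-en-1-one | COc1ccc(C(=O)/C=C/c2ccc(O[Si](C)(C)C(C)(C)C)c(O[Si](C)(C)C(C)(C)C)c2)c(O)c1C/C=C(\C)CO[Si](C)(C)C(C)(C)C
A7 | alternative 3 | (2S,4S)-cis-4-methoxyflavan with 7-methoxy, 8-[(E)-4-(tert-butyldimethylsilyloxy)-3-methylbut-2-enyl] and 3',4'-diacetoxy groups | COc1ccc2c(c1C/C=C(\C)CO[Si](C)(C)C(C)(C)C)O[C@H](c1ccc(OC(C)=O)c(OC(C)=O)c1)C[C@@H]2OC
A8 | alternative 3 | 6-(dimethoxymethyl)-3-methoxy-2-[(2E)-4-(tert-butyldimethylsilyloxy)-3-methylbut-2-en-1-yl]phenol | COc1ccc(C(OC)OC)c(O)c1C/C=C(\C)CO[Si](C)(C)C(C)(C)C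
A9 | alternative 3 | 4-ethenyl-1,2-phenylene diacetate (3,4-diacetoxystyrene) | C=Cc1ccc(OC(C)=O)c(OC(C)=O)c1
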